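## Analysis of the target

- The target is an isoflavone: benzo ring A is fused to the 4-pyranone ring C (a chromen-4-one), C2 is a CH, and C3 carries the 2,4,5-trimethoxyphenyl ring B.
- Ring A is fully substituted: OH at C5 (hydrogen-bonded to the C4 carbonyl), prenyl at C6, OMe at C7 and OH at C8, with the fusion carbons C4a and C8a in the remaining positions.
- There is no stereocenter, so every problem is constitutional: the order of four different substituents on ring A, and the C3–C1' bond.
- Sensitive groups:
  - The C5/C8 hydroxyls form a para-hydroquinone that oxidises in air, faster in base.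
  - The prenyl olefin reacts with electrophiles and soft metal oxidants and can cyclise onto the C5 hydroxyl in acid.
  - The pyranone opens at C2 in aqueous alkali.
  - Ring B is a para-dimethoxyarene that strong oxidants turn into a quinone.
- The hard part is the hexasubstituted ring A, above all the prenyl group at C6 between C5-OH and C7-OMe, and the moment at which it is introduced.
- The strategy rests on the position of ring B. It sits on C3, next to the carbonyl, whereas an aldol-derived chalcone has it one carbon further out. An oxidative 1,2-aryl shift connects the two, and the ortho- and para-methoxy groups make ring B an excellent migrating group.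
- A second feature is used afterwards: the C5 and C8 oxygens are para, so ring A can be raised to a quinone whose only unsubstituted carbon is C6.

## Retrosynthetic reasoning

**C6–prenyl bond (14 to 12 and 13).** This bond is cut first. The prenyl olefin would not survive the oxidative rearrangement that builds the isoflavone, so it must arrive last. Ring A of 14 is a hydroquinone, so the prenyl group can come from allylstannane 13 adding to quinone 12. In 12 the quinone ring has a single CH, C6, and the addition returns ring A to the hydroquinone oxidation level of the target.

**Oxidation level (12 to 11).** Quinone 12 is the two-electron oxidation product of hydroquinone 11. Only ring A of 11 carries free phenols, so a mild oxidant should leave ring B and ring C alone.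

**O1–C2 bond and the two acetals (11 to 9 through 10).** Ring C is opened at O1–C2. In 9, C2 is a dimethyl acetal carbon, already at the aldehyde oxidation level, and the C2' hydroxyl is the only free phenol. Acid closes the ring and expels two molecules of alcohol. The order matters. A MOM ether ortho to an aryl ketone is the most acid-labile kind, and if the C6' oxygen were freed before closure it could close the ring instead and give the 5,6-dihydroxy isomer. Closure is therefore planned first, in an aprotic medium, to give 10. Only then are the MOM groups exchanged away, in the same flask, to give 11.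

**C3–C1' bond (9 to 8).** This is the strategic disconnection. Moving ring B back from the carbon α to the ketone to the β-carbon, and taking the acetal carbon back to an alkene carbon, gives chalcone 8. Forward, trivalent thallium must attack the enone, ring B must migrate rather than the aroyl group, and the cation left behind must be trapped as the acetal. Nothing else in 8 may be oxidised, which is why 8 carries no prenyl group and only one free, chelated phenol.

**Cα=Cβ bond (8 to 6 and 7).** The enone is an aldol condensation product of methyl ketone 6 and aldehyde 7. This brings in ring B complete, with all three methoxy groups, from a commercial aldehyde.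

**Oxygen pattern of ring A (6 back to 1).** Ketone 6 differs from symmetric diol 1 by one extra oxygen and by differentiated protection.
- The extra oxygen is placed by hydroxylation para to a free phenol, which takes 2 to 4 by way of aryl sulfate 3.
- That free phenol of 2 ends up as the C5 oxygen of the target, and the oxygen next to the new hydroxyl ends up as O1.
- The oxygen that is masked in 2 must therefore be the one set free in 6, and the other two must be capped in between (5).
- A benzyl ether on 2 is used because it survives the hydroxylation and is removed by hydrogenolysis without touching the MOM acetals.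

## Alternatives that were turned down

**Alternative 1: ring B built by Dötz benzannulation.**
- Disconnection: ring B is cut at C5'–C6', C1'–C2' and C2'–C3', leaving 3-ethynylchromone A2 and an alkenyl(methoxy)carbene complex of chromium.
- Forward key step: the carbene carbon, the two alkyne carbons, a carbonyl ligand and the vinyl carbons assemble ring B as phenol A1, with the new hydroxyl at C2'. O-methylation and MOM removal would follow.
- For it: the alkyne fixes where ring B joins C3, so no migratory-aptitude question arises. The prenyl olefin should tolerate the carbene complex. A1 has a differentiated C2' oxygen, useful for analogues.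
- Against it: ring B is commercial, complete, as aldehyde 7, so building it is effort spent on the easy part. A2 needs the whole prenylated ring A and a C3 alkynylation first, so the key step does nothing for the hexasubstituted ring. The chromone C2 is a Michael acceptor towards the carbene complex, hindered alkynes can divert to five-membered products, and the chromium reagent is stoichiometric.
- Comparison: it is at least as good on C3–aryl regiocontrol. The chosen route offers a shorter sequence, because ring B arrives by an aldol and the prenyl problem is solved separately at the quinone.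

**Alternative 2: chalcone epoxide and 1,2-aroyl shift.**
- Disconnection: the C3–C4 bond is traced back to trans-epoxide A4 of a 2'-O-allyl chalcone that already carries the prenyl group.
- Forward key step: a Lewis acid opens the epoxide at the benzylic carbon and the aroyl group moves to that carbon, giving formyl ketone A3. Removal of the allyl group, cyclodehydration and MOM removal would follow.
- For it: no thallium. Nucleophilic epoxidation does not touch an isolated trisubstituted olefin, so the prenyl group could be carried from the start and the quinone detour avoided.
- Against it: ring B is not the migrating group here. Its donors only make the benzylic C–O bond so labile that the epoxide may open before it can be handled, or divert to hydride shift. The C2' phenol must be masked, or it attacks the epoxide, and unmasking costs a step. A3 is an α-aryl β-keto aldehyde that loses its formyl group easily. The Lewis acid meets a prenyl group and two MOM acetals. The prenylated pentasubstituted acetophenone it starts from has no short access.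
- Comparison: it is stronger on metal toxicity and on carrying the prenyl group. The chosen route offers a rearrangement that ring B's methoxy groups accelerate, a free phenol that closes ring C without a deprotection, and a defined way to reach C6.

**Alternative 3: quinoketene and enamine annulation of ring C.**
- Disconnection: both bonds joining ring A to the C2–C3 unit, C3–C4 and O1–C2, are cut, giving benzodioxinone A7 and enamine A6.
- Forward key step: light or heat cleaves the dioxinone ring of A7 to an ortho-quinoid ketene. The enamine intercepts it, and loss of the amine gives protected isoflavone A5, one deprotection from the target.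
- For it: it is the most convergent plan, makes both ring C bonds in one operation, and is neutral and metal-free. Prenyl and MOM groups should pass untouched.
- Against it: A7 is a salicylic acid derivative carrying every substituent of ring A, prenyl included, so the real difficulty is moved to a compound harder to reach than acetophenone 1. A6 derives from an electron-rich arylacetaldehyde, which needs a one-carbon homologation of 7 and is prone to hydrolysis and self-condensation. The ketene is flanked by the C5 MOM ether, and enamines can also react with ketenes at carbon only.
- Comparison: it is better on convergence and avoids the heavy metal. The chosen route uses 7 as bought and builds ring A stepwise from cheap 1.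

Key step: step 6

Assumption: stannane 13 is taken as a catalogue reagent, and the target is handled as the hydroquinone drawn, under inert gas.

## Route

Step 1
Reactants: 1 1-(2,6-dihydroxy-4-methoxyphenyl)ethanone
Product: 2 1-[2-(benzyloxy)-6-hydroxy-4-methoxyphenyl]ethanone
Conditions: BnBr (1.05 eq), K2CO3 (1.1 eq), acetone, reflux
Reagents that add atoms: benzyl bromide, BrCc1ccccc1
Why: Williamson etherification; after the first O-alkylation the remaining hydroxyl is locked in a hydrogen bond to the acetyl carbonyl and is far less nucleophilic, so the symmetric diol should stop at the monoether.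

Step 2
Reactants: 2 1-[2-(benzyloxy)-6-hydroxy-4-methoxyphenyl]ethanone
Product: 4 1-[2-(benzyloxy)-3,6-dihydroxy-4-methoxyphenyl]ethanone, via potassium aryl sulfate 3 (not isolated)
Conditions: K2S2O8 (1.1 eq), 2 M NaOH, pyridine, 15 °C; then HCl to pH 1, 85 °C
Reagents that add atoms: potassium peroxodisulfate, [K+].[K+].[O-]S(=O)(=O)OOS(=O)(=O)[O-]
Why: Elbs persulfate oxidation; the phenoxide attacks the peroxide oxygen through its free para carbon to give the aryl sulfate, which hot dilute acid hydrolyses to the quinol. The benzyl ether should tolerate both stages, and unreacted 2 can be recovered before the hydrolysis.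

Step 3
Reactants: 4 1-[2-(benzyloxy)-3,6-dihydroxy-4-methoxyphenyl]ethanone
Product: 5 1-[2-(benzyloxy)-4-methoxy-3,6-bis(methoxymethoxy)phenyl]ethanone
Conditions: NaH (2.4 eq), MOMCl (2.6 eq), DMF, 0 °C → rt, Ar
Reagents that add atoms: chloromethyl methyl ether, COCCl
Why: O-alkylation of both phenoxides; NaH in DMF is chosen because the C6 hydroxyl is chelated and resists weaker bases, and air is excluded so that the quinol dianion is not oxidised.

Step 4
Reactants: 5 1-[2-(benzyloxy)-4-methoxy-3,6-bis(methoxymethoxy)phenyl]ethanone
Product: 6 1-[2-hydroxy-4-methoxy-3,6-bis(methoxymethoxy)phenyl]ethanone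
Conditions: H2 (1 atm), 10% Pd/C, EtOAc, rt
Reagents that add atoms: none
Why: Hydrogenolysis of the benzyl ether under neutral conditions; the MOM acetals and the hindered aryl ketone should be inert, so only the oxygen that becomes O1 is set free.

Step 5
Reactants: 6 1-[2-hydroxy-4-methoxy-3,6-bis(methoxymethoxy)phenyl]ethanone; 7 2,4,5-trimethoxybenzaldehyde
Product: 8 (E)-1-[2-hydroxy-4-methoxy-3,6-bis(methoxymethoxy)phenyl]-3-(2,4,5-trimethoxyphenyl)prop-2-en-1-one
Conditions: KOH (50% aq), EtOH, rt
Reagents that add atoms: none
Why: Claisen–Schmidt condensation; the methyl ketone enolate adds to the non-enolisable aldehyde and the aldol loses water by E1cB to the conjugated (E)-enone, the thermodynamic isomer. MOM ethers are inert to KOH, and as its phenoxide the C2' oxygen should not close to the flavanone.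

Step 6
Reactants: 8 (E)-1-[2-hydroxy-4-methoxy-3,6-bis(methoxymethoxy)phenyl]-3-(2,4,5-trimethoxyphenyl)prop-2-en-1-one
Product: 9 1-[2-hydroxy-4-methoxy-3,6-bis(methoxymethoxy)phenyl]-3,3-dimethoxy-2-(2,4,5-trimethoxyphenyl)propan-1-one (racemic)
Conditions: Tl(NO3)3·3H2O (1.2 eq), MeOH–HC(OMe)3 3:1, 0 °C → rt
Reagents that add atoms: methanol, CO
Why: Oxidative 1,2-aryl rearrangement of a chalcone by trivalent thallium, the established isoflavone entry from 2'-hydroxychalcones. The electrophilic thallium salt adds to the enone double bond so that the metal is bound at Cα and methanol at the benzylic Cβ, the regiochemistry following from stabilisation of positive charge at Cβ by ring B. The C–Tl bond then ionises with reduction to monovalent thallium, and ring B shifts from Cβ to Cα through a bridged phenonium ion as the metal leaves; this makes the Cα–C1' bond, the future C3–C1' bond. The cation left at Cβ is an oxocarbenium ion and is captured by methanol as the dimethyl acetal, so Cβ ends at the aldehyde oxidation level needed for C2. No ring is closed, and the new stereocenter at Cα is formed racemic without consequence because it becomes the sp2 carbon C3 in step 7. The step needs attack on the enone rather than on the arenes or the phenol, and aryl rather than aroyl migration: the three methoxy groups of ring B, two of them ortho and para to the migrating carbon, secure both, while the C2' hydroxyl is deactivated by its hydrogen bond to the carbonyl and no isolated olefin is present. The orthoformate keeps the medium dry, and the reaction is stopped at room temperature before the nitric acid set free can attack the MOM acetals.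

Step 7
Reactants: 9 1-[2-hydroxy-4-methoxy-3,6-bis(methoxymethoxy)phenyl]-3,3-dimethoxy-2-(2,4,5-trimethoxyphenyl)propan-1-one
Product: 11 5,8-dihydroxy-7-methoxy-3-(2,4,5-trimethoxyphenyl)chromen-4-one, via bis-MOM isoflavone 10 (not isolated)
Conditions: PPTS (0.2 eq), toluene, 5 Å MS, 90 °C; then 3 M HCl in MeOH, 50 °C, Ar
Reagents that add atoms: none
Why: Acid-catalysed acetal cyclisation; the dimethyl acetal ionises, the chelated C2' hydroxyl (the only free phenol) adds to the oxocarbenium carbon, and loss of the second methanol gives the pyranone. In the aprotic first stage the MOM acetals have no nucleophile to be transferred to, so the ring should close through the intended oxygen before any C6' oxygen is freed. The second stage is ordinary acetal exchange that hands both methoxymethyl groups to methanol.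

Step 8
Reactants: 11 5,8-dihydroxy-7-methoxy-3-(2,4,5-trimethoxyphenyl)chromen-4-one
Product: 12 7-methoxy-3-(2,4,5-trimethoxyphenyl)chromene-4,5,8-trione
Conditions: Ag2O (3 eq), Na2SO4, CH2Cl2, rt, dark
Reagents that add atoms: none
Why: Two-electron oxidation of a para-hydroquinone to the quinone by Ag2O under neutral, heterogeneous conditions; the ether-only ring B and the pyranone should be out of its reach, and Na2SO4 takes up the water formed.

Step 9
Reactants: 12 7-methoxy-3-(2,4,5-trimethoxyphenyl)chromene-4,5,8-trione; 13 tributyl(3-methylbut-2-enyl)stannane
Product: 14 5,8-dihydroxy-7-methoxy-6-(3-methylbut-2-enyl)-3-(2,4,5-trimethoxyphenyl)chromen-4-one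
Conditions: BF3·OEt2 (2.5 eq), CH2Cl2, −78 → −20 °C; aq NH4Cl, Ar
Reagents that add atoms: none
Why: Lewis-acid-promoted addition of an allylstannane to a quinone; the stannane should attack the C8 carbonyl (the one not deactivated as a vinylogous ester) through its γ-carbon, and a [3,3] shift then moves the group to C6, the only CH of the quinone ring, with a second allylic transposition that restores the linear prenyl group. Tautomerisation gives the hydroquinone directly, which is the oxidation level of the target.

## Compound list

1 | 1-(2,6-dihydroxy-4-methoxyphenyl)ethanone | CC(=O)c1c(O)cc(OC)cc1O | starting material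
2 | 1-[2-(benzyloxy)-6-hydroxy-4-methoxyphenyl]ethanone | CC(=O)c1c(O)cc(OC)cc1OCc1ccccc1 | intermediate
3 | potassium 3-acetyl-2-(benzyloxy)-4-hydroxy-6-methoxyphenyl sulfate | CC(=O)c1c(O)cc(OC)c(OS(=O)(=O)[O-])c1OCc1ccccc1.[K+] | intermediate (not isolated)
4 | 1-[2-(benzyloxy)-3,6-dihydroxy-4-methoxyphenyl]ethanone | CC(=O)c1c(O)cc(OC)c(O)c1OCc1ccccc1 | intermediate
5 | 1-[2-(benzyloxy)-4-methoxy-3,6-bis(methoxymethoxy)phenyl]ethanone | CC(=O)c1c(OCOC)cc(OC)c(OCOC)c1OCc1ccccc1 | intermediate
6 | 1-[2-hydroxy-4-methoxy-3,6-bis(methoxymethoxy)phenyl]ethanone | CC(=O)c1c(OCOC)cc(OC)c(OCOC)c1O | intermediate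
7 | 2,4,5-trimethoxybenzaldehyde | COc1cc(OC)c(C=O)cc1OC | starting material
8 | (E)-1-[2-hydroxy-4-methoxy-3,6-bis(methoxymethoxy)phenyl]-3-(2,4,5-trimethoxyphenyl)prop-2-en-1-one | COCOc1c(O)c(C(=O)/C=C/c2cc(OC)c(OC)cc2OC)c(OCOC)cc1OC | intermediate
9 | 1-[2-hydroxy-4-methoxy-3,6-bis(methoxymethoxy)phenyl]-3,3-dimethoxy-2-(2,4,5-trimethoxyphenyl)propan-1-one (racemic) | COCOc1c(O)c(C(=O)C(C(OC)OC)c2cc(OC)c(OC)cc2OC)c(OCOC)cc1OC | intermediate
10 | 7-methoxy-5,8-bis(methoxymethoxy)-3-(2,4,5-trimethoxyphenyl)chromen-4-one | COCOc1c(OC)cc(OCOC)c2c(=O)c(-c3cc(OC)c(OC)cc3OC)coc12 | intermediate (not isolated)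
11 | 5,8-dihydroxy-7-methoxy-3-(2,4,5-trimethoxyphenyl)chromen-4-one | COc1cc(O)c2c(=O)c(-c3cc(OC)c(OC)cc3OC)coc2c1O | intermediate
12 | 7-methoxy-3-(2,4,5-trimethoxyphenyl)chromene-4,5,8-trione | COC1=CC(=O)C2=C(OC=C(c3cc(OC)c(OC)cc3OC)C2=O)C1=O | intermediate
13 | tributyl(3-methylbut-2-enyl)stannane | CCCC[Sn](CCCC)(CCCC)CC=C(C)C | starting material
14 | 5,8-dihydroxy-7-methoxy-6-(3-methylbut-2-enyl)-3-(2,4,5-trimethoxyphenyl)chromen-4-one | COc1cc(OC)c(-c2coc3c(O)c(OC)c(CC=C(C)C)c(O)c3c2=O)cc1OC | target

## Step count and least certain steps

Total: 9 steps. Longest linear sequence: 9 steps, from 1 to 14; compounds 7 and 13 enter as bought.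

**Step 6 (key step).** The likeliest failures are oxidation of the very electron-rich ring B or of the chelated phenol by trivalent thallium instead of oxythallation of the enone, and partial loss of the MOM acetals to the nitric acid released during the reaction. Ring closure of the phenol onto the activated double bond, an aurone-type pathway, is a further possibility. The fallback drops the aryl shift and makes the C3–C1' bond by cross-coupling. It sets out from 6: heating with N,N-dimethylformamide dimethyl acetal should give (E)-3-(dimethylamino)-1-[2-hydroxy-4-methoxy-3,6-bis(methoxymethoxy)phenyl]prop-2-en-1-one F1. I2 and pyridine in CHCl3 should close ring C with iodination to 3-iodo-7-methoxy-5,8-bis(methoxymethoxy)chromen-4-one F2. Suzuki–Miyaura coupling of F2 with (2,4,5-trimethoxyphenyl)boronic acid (Pd(PPh3)4, Na2CO3, DME–H2O, 80 °C) would give 10, which rejoins the route at the second stage of step 7.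

**Step 7.** The risk is loss of the C6' MOM group before the ring has closed, after which closure through the wrong oxygen would lead to the 5,6-dihydroxy isomer. Slow closure under the weak acid of the first stage would make this worse. The fallback removes the ambiguity by making ring A symmetric at the closure and adding the C8 oxygen afterwards. It sets out from 1:
- MOMCl and K2CO3 in acetone should give 1-[2-hydroxy-4-methoxy-6-(methoxymethoxy)phenyl]ethanone F3.
- Condensation with 7 (KOH, EtOH) would give (E)-1-[2-hydroxy-4-methoxy-6-(methoxymethoxy)phenyl]-3-(2,4,5-trimethoxyphenyl)prop-2-en-1-one F4.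
- Tl(NO3)3 in MeOH would give 1-[2-hydroxy-4-methoxy-6-(methoxymethoxy)phenyl]-3,3-dimethoxy-2-(2,4,5-trimethoxyphenyl)propan-1-one F5.
- Methanolic HCl would give 5-hydroxy-7-methoxy-3-(2,4,5-trimethoxyphenyl)chromen-4-one F6; whichever ortho oxygen closes, the same compound results.
- Elbs oxidation of F6 (K2S2O8, aq NaOH, pyridine) is directed para to the C5 hydroxyl, to C8, through potassium 5-hydroxy-7-methoxy-4-oxo-3-(2,4,5-trimethoxyphenyl)chromen-8-yl sulfate F7. Acid hydrolysis returns to the route at 11.

The price is a low-yielding hydroxylation late in the sequence, on a pyranone that is sensitive to alkali.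

**Step 9.** Three things may go wrong.
- The stannane may attack the C5 carbonyl, or couple directly through its γ-carbon, giving a 1,1-dimethylallyl group or displacing the C7 methoxy group.
- Redox exchange between the product hydroquinone and unreacted quinone may occur; a wash with aq Na2S2O4 would guard against it.
- The Lewis acid may cyclise the prenyl group onto the C5 hydroxyl if the mixture warms.

The fallback is electrophilic instead of nucleophilic and skips the quinone. It sets out from 11 and ends at 14 in one operation: Friedel–Crafts prenylation with 2-methylbut-3-en-2-ol and BF3·OEt2 in dioxane at room temperature, where C6 is the only free position of ring A and is activated by three oxygens. It makes no new intermediate, but O-alkylation and attack on ring B would have to be separated off.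

**Step 2.** Elbs oxidations typically stop at partial conversion, and the quinol formed is itself oxidised by persulfate to dark polymeric material. The fallback is a Teuber oxidation followed by reduction. It sets out from 2: (KSO3)2NO in buffered aqueous acetone should oxidise the free para position to 2-acetyl-3-(benzyloxy)-5-methoxycyclohexa-2,5-diene-1,4-dione F8, and Na2S2O4 would reduce F8 to 4, where the route continues.

## Further compounds

F1 | step 6 | (E)-3-(dimethylamino)-1-[2-hydroxy-4-methoxy-3,6-bis(methoxymethoxy)phenyl]prop-2-en-1-one | CN(C)/C=C/C(=O)c1c(O)c(OCOC)c(OC)cc1OCOC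
F2 | step 6 | 3-iodo-7-methoxy-5,8-bis(methoxymethoxy)chromen-4-one | COCOc1c(OC)cc(OCOC)c2c(=O)c(I)coc12
F3 | step 7 | 1-[2-hydroxy-4-methoxy-6-(methoxymethoxy)phenyl]ethanone | CC(=O)c1c(O)cc(OC)cc1OCOC
F4 | step 7 | (E)-1-[2-hydroxy-4-methoxy-6-(methoxymethoxy)phenyl]-3-(2,4,5-trimethoxyphenyl)prop-2-en-1-one | COCOc1cc(OC)cc(O)c1C(=O)/C=C/c1cc(OC)c(OC)cc1OC
F5 | step 7 | 1-[2-hydroxy-4-methoxy-6-(methoxymethoxy)phenyl]-3,3-dimethoxy-2-(2,4,5-trimethoxyphenyl)propan-1-one (racemic) | COCOc1cc(OC)cc(O)c1C(=O)C(C(OC)OC)c1cc(OC)c(OC)cc1OC
F6 | step 7 | 5-hydroxy-7-methoxy-3-(2,4,5-trimethoxyphenyl)chromen-4-one | COc1cc(O)c2c(=O)c(-c3cc(OC)c(OC)cc3OC)coc2c1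
F7 | step 7 | potassium 5-hydroxy-7-methoxy-4-oxo-3-(2,4,5-trimethoxyphenyl)chromen-8-yl sulfate | COc1cc(O)c2c(=O)c(-c3cc(OC)c(OC)cc3OC)coc2c1OS(=O)(=O)[O-].[K+]
F0 | step 9 | none | none
F8 | step 2 | 2-acetyl-3-(benzyloxy)-5-methoxycyclohexa-2,5-diene-1,4-dione | CC(=O)C1=C(OCc2ccccc2)C(=O)C(OC)=CC1=O
A1 | alternative 1 | 3-(2-hydroxy-4,5-dimethoxyphenyl)-7-methoxy-5,8-bis(methoxymethoxy)-6-(3-methylbut-2-enyl)chromen-4-one | COc1cc(O)c(-c2coc3c(OCOC)c(OC)c(CC=C(C)C)c(OCOC)c3c2=O)cc1OC
A2 | alternative 1 | 3-ethynyl-7-methoxy-5,8-bis(methoxymethoxy)-6-(3-methylbut-2-enyl)chromen-4-one | C#Cc1coc2c(OCOC)c(OC)c(CC=C(C)C)c(OCOC)c2c1=O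
A3 | alternative 2 | 3-[4-methoxy-3,6-bis(methoxymethoxy)-5-(3-methylbut-2-enyl)-2-(prop-2-enyloxy)phenyl]-3-oxo-2-(2,4,5-trimethoxyphenyl)propanal (racemic) | C=CCOc1c(OCOC)c(OC)c(CC=C(C)C)c(OCOC)c1C(=O)C(C=O)c1cc(OC)c(OC)cc1OC
A4 | alternative 2 | [4-methoxy-3,6-bis(methoxymethoxy)-5-(3-methylbut-2-enyl)-2-(prop-2-enyloxy)phenyl][trans-3-(2,4,5-trimethoxyphenyl)oxiran-2-yl]methanone (racemic, one enantiomer drawn) | C=CCOc1c(OCOC)c(OC)c(CC=C(C)C)c(OCOC)c1C(=O)[C@@H]1O[C@H]1c1cc(OC)c(OC)cc1OC
A5 | alternative 3 | 7-methoxy-5,8-bis(methoxymethoxy)-6-(3-methylbut-2-enyl)-3-(2,4,5-trimethoxyphenyl)chromen-4-one | COCOc1c(OC)c(CC=C(C)C)c(OCOC)c2c(=O)c(-c3cc(OC)c(OC)cc3OC)coc12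
A6 | alternative 3 | 4-[(E)-2-(2,4,5-trimethoxyphenyl)ethenyl]morpholine | COc1cc(OC)c(/C=C/N2CCOCC2)cc1OC
A7 | alternative 3 | 7-methoxy-5,8-bis(methoxymethoxy)-2,2-dimethyl-6-(3-methylbut-2-enyl)-1,3-benzodioxin-4-one | CC1(C)OC(=O)c2c(OCOC)c(CC=C(C)C)c(OC)c(OCOC)c2O1
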